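**Plan**
1. Numbering follows the ent-kaurane skeleton: A ring = C1–C5 + C10; δ-lactone = C7–C8–C9–C10–C20–O; C ring = C8, C9, C11–C14; D ring = C8, C13–C16 (C17 = exocyclic CH2).
2. The A ring holds the γ,δ-unsaturated aldehyde array O=C6–C5–C4–C3=C2 directly beside the C1 ketone, between the quaternary carbons C4 and C10. A retro-Claisen cut of C4–C5 turns it into a 2-(2-methylprop-1-enyl)-2H-pyran-3(4H)-one spiro-fused at C10 (temporary ring O–C2–C1–C10–C5=C6), which is the cyclo-acetal of a C2 α-hydroxy ketone with a C6 acetal.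
3. Further cuts: C1–C2 (acyl chloride + alkenylzirconium), C5–C10 (Ireland–Claisen), C10–C20 and O–C7 (aldol, lactonisation), C13–C16 (ketyl–alkyne), C8–C15 (ester aldol), C8–C9 and C11–C12 (Michael/aldol annulation of 1 and 2).
4. Forward order: ring C, then the C8 quaternary centre, D ring, δ-lactone, C10 quaternary centre and its two arms, then in one operation the temporary pyran ring and the A ring (last ring), then desilylation.
5. Stereocentres: C9 from the prolinol catalyst; C8 by addition anti to the C9 arm; C15 from the Ru/TsDPEN catalyst; C13 from the bridging geometry; C10 by outer-face [3,3] on the locked lactone; C2 from a chiral oxaziridine; C5 by suprafacial transfer from C2 in the key step.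

Key step: step 17

Remark: 1, 2, 3-(trimethylsilyl)prop-2-ynal and 3-methylbut-1-yne are taken as catalogue chemicals; descriptors with locants 2–15 in later names refer to the skeleton numbering above.

**Step 1**
Reactants: 1 benzyl 4-oxobutanoate; 2 methyl (E)-4-oxopent-2-enoate
Product: 4 methyl (2R)-2-[2-(benzyloxy)-2-oxoethyl]-5-oxocyclohex-3-ene-1-carboxylate (C1 epimers), via Michael adduct 3 (not isolated)
Conditions: (R)-α,α-diphenylprolinol TMS ether (10 mol%), 4-nitrophenol (10 mol%), toluene, 0 °C to rt; then TsOH·H2O (20 mol%), 40 °C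
Reagents that add atoms: none
Why: Enamine Michael addition to the ketone-activated β-carbon of 2, then aldol condensation of the methyl ketone onto the aldehyde (organocatalytic Robinson-type annulation), closes ring C; the (R)-catalyst shields one enamine face and sets C9, and the epimerisable C8 centre is reset in step 4.

**Step 2**
Reactants: 4 cyclohexenone benzyl ester
Product: 5 2-[(1S)-2-(methoxycarbonyl)-4-oxocyclohexyl]acetic acid (C2 epimers)
Conditions: H2 (1 atm), 10% Pd/C, EtOAc, rt
Reagents that add atoms: none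
Why: Catalytic hydrogenation saturates the C11=C12 alkene and hydrogenolyses the benzyl ester in one operation, giving the free acid needed for selective enolisation in step 4; C9 is not touched.

**Step 3**
Reactants: 5 keto acid
Product: 6 2-[(8S)-7-(methoxycarbonyl)-1,4-dioxaspiro[4.5]decan-8-yl]acetic acid
Conditions: 2-ethyl-2-methyl-1,3-dioxolane (solvent), TsOH·H2O (5 mol%), rt
Reagents that add atoms: 2-ethyl-2-methyl-1,3-dioxolane, CCC1(C)OCCO1
Why: Acid-catalysed transketalisation protects the C13 ketone without free glycol, so the carboxylic acid is not esterified.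

**Step 4**
Reactants: 6 ketal acid
Product: 7 2-[(7S,8S)-7-[1-hydroxy-3-(trimethylsilyl)prop-2-yn-1-yl]-7-(methoxycarbonyl)-1,4-dioxaspiro[4.5]decan-8-yl]acetic acid (C15 epimers)
Conditions: LDA (2.2 equiv), THF, −78 to −40 °C; 3-(trimethylsilyl)prop-2-ynal, −78 °C; AcOH quench; used at once
Reagents that add atoms: 3-(trimethylsilyl)prop-2-ynal, C[Si](C)(C)C#CC=O
Why: The carboxylate resists a second deprotonation, so only the C8 ester enolate forms; its aldol addition to the ynal should build the C8 quaternary centre anti to the C9 arm, which sits axial to avoid A(1,3) strain, and the C15 mixture is corrected in steps 5 and 7.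

**Step 5**
Reactants: 7 aldol adduct
Product: 8 2-[(7S,8S)-7-(methoxycarbonyl)-7-[3-(trimethylsilyl)prop-2-ynoyl]-1,4-dioxaspiro[4.5]decan-8-yl]acetic acid
Conditions: Dess–Martin periodinane, NaHCO3, CH2Cl2, 0 °C to rt
Reagents that add atoms: none
Why: Dess–Martin oxidation of the propargylic alcohol gives the non-enolisable ynone, which removes the uncontrolled C15 centre and the risk of δ-lactonisation with the acid.

**Step 6**
Reactants: 8 ynone acid
Product: 9 methyl (7S,8S)-8-[2-(allyloxy)-2-oxoethyl]-7-[3-(trimethylsilyl)prop-2-ynoyl]-1,4-dioxaspiro[4.5]decane-7-carboxylate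
Conditions: allyl bromide (1.2 equiv), KHCO3, DMF, rt
Reagents that add atoms: allyl bromide, C=CCBr
Why: SN2 O-alkylation of the carboxylate under bicarbonate leaves the base-sensitive ynone intact and installs the ester needed for the Ireland–Claisen step.

**Step 7**
Reactants: 9 ynone allyl ester
Product: 10 methyl (7S,8S)-8-[2-(allyloxy)-2-oxoethyl]-7-[(1S)-1-hydroxy-3-(trimethylsilyl)prop-2-yn-1-yl]-1,4-dioxaspiro[4.5]decane-7-carboxylate
Conditions: RuCl[(S,S)-TsDPEN](p-cymene) (2 mol%), HCO2H/Et3N (5:2), CH2Cl2, rt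
Reagents that add atoms: none
Why: Noyori asymmetric transfer hydrogenation is chemoselective for the ynone C=O and catalyst-controlled; with the alkynyl group as the π substituent the (S,S) catalyst should give the carbinol with the C15 configuration of the target.

**Step 8**
Reactants: 10 propargylic alcohol
Product: 11 15-O-TBS ether of 10
Conditions: TBSOTf, 2,6-lutidine, CH2Cl2, −78 to 0 °C
Reagents that add atoms: tert-butyldimethylsilyl triflate, CC(C)(C)[Si](C)(C)OS(=O)(=O)C(F)(F)F
Why: Silylation with the triflate protects the hindered carbinol before it can translactonise onto the allyl ester.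

**Step 9**
Reactants: 11 TBS ether
Product: 13 methyl (1S,2S)-2-[2-(allyloxy)-2-oxoethyl]-1-[(1R)-1-[(tert-butyldimethylsilyl)oxy]prop-2-yn-1-yl]-5-oxocyclohexane-1-carboxylate, via terminal alkyne ketal 12 (not isolated)
Conditions: K2CO3 (0.2 equiv), allyl alcohol, rt; concentrate; then 1 M HCl, THF, rt
Reagents that add atoms: water, O
Why: Carbonate in allyl alcohol cleaves the alkynyl C–Si bond while any exchange at the allyl ester is degenerate, and aqueous acid then hydrolyses the dioxolane without removing the hindered TBS ether.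

**Step 10**
Reactants: 13 keto alkyne
Product: 14 (8S,9S,13S,15R)-bicyclo[3.2.1]octane diester (13-OH; 15-OTBS; 16-methylene; C8 CO2Me; C9 CH2CO2allyl)
Conditions: SmI2 (3 equiv), HMPA (12 equiv), t-BuOH (2 equiv), THF, 0 °C to rt
Reagents that add atoms: none
Why: SmI2 ketyl–alkyne radical cyclisation (5-exo-dig from C13 onto C16) gives the bridgehead carbinol and the exocyclic methylene; C13 is fixed because the two-carbon bridge can only span ring C in a 1,3-diaxial way.

**Step 11**
Reactants: 14 D-ring diester
Product: 16 (8S,9S,13S,15R)-7,20-δ-lactone with the allyl ester on C10 (C10 epimers), via hydroxymethyl ester 15 (not isolated)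
Conditions: LDA (2.2 equiv), THF, −78 °C; CH2O gas, −78 °C; AcOH quench; then 1-hydroxy-3-isothiocyanatotetrabutyldistannoxane (5 mol%), toluene, 90 °C
Reagents that add atoms: formaldehyde, C=O
Why: The only enolisable ester (C8 is quaternary) adds to formaldehyde (aldol), and neutral tin-catalysed transesterification closes the lactone onto the cis C7 ester without base, which would cause β-elimination; C10 is still a mixture.

**Step 12**
Reactants: 16 lactone allyl ester
Product: 19 (8S,9S,10R,13S,15R)-C10-allyl lactone acid (13-OTMS; 15-OTBS), via silyl ketene acetal 17 (not isolated), via trimethylsilyl ester 18 (not isolated)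
Conditions: TMSCl (6 equiv)/Et3N, THF, −100 °C, then LDA (2.3 equiv) added (internal quench); −78 °C to rt, then 45 °C; pH 5 buffer work-up
Reagents that add atoms: chlorotrimethylsilane, C[Si](C)(C)Cl
Why: Ireland–Claisen rearrangement: the enolate is silylated as it forms (the C13 alkoxide too), and the exocyclic ketene acetal passes allyl through a chair [3,3] transition state to the outer face of C10, because the inner face lies over ring C (C12–H, C14–H) of the bridged, locked bicycle; C5 should therefore end cis to H9 as in the target.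

**Step 13**
Reactants: 19 lactone acid
Product: 21 (8S,9S,10R,13S,15R)-(E)-enone (C1 ketone bearing CH=CH–CHMe2), via acid chloride 20 (not isolated)
Conditions: 1-chloro-N,N,2-trimethylprop-1-en-1-amine, CH2Cl2, 0 °C; separately 3-methylbut-1-yne, Cp2Zr(H)Cl, THF, rt; combine, CuI (10 mol%), rt
Reagents that add atoms: 3-methylbut-1-yne, CC(C)C#C
Why: Neutral acid chloride formation, then copper-catalysed acylation of the (E)-alkenylzirconocene from syn hydrozirconation (Negishi-type acylation), gives the E enone; the acid chloride is far more electrophilic than the hindered lactone.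

**Step 14**
Reactants: 21 enone
Product: 23 C6 aldehyde (C10 arm CH2CHO), via diol 22 (not isolated)
Conditions: K2OsO4·2H2O (2 mol%), NaIO4 (4 equiv), 2,6-lutidine, dioxane/H2O 3:1, rt
Reagents that add atoms: sodium periodate (oxygen source for the osmium cycle), [Na+].[O-]I(=O)(=O)=O
Why: Lemieux–Johnson cleavage should select the unhindered monosubstituted alkene, since the enone alkene is electron-poor and the exocyclic methylene is flanked by the silyloxy-bearing carbons C13 and C15.

**Step 15**
Reactants: 23 aldehyde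
Product: 24 C6 dimethyl acetal (13-OH free; 15-OTBS)
Conditions: HC(OMe)3 (5 equiv), PPTS (10 mol%), MeOH, rt
Reagents that add atoms: trimethyl orthoformate, COC(OC)OC
Why: Orthoformate acetalisation protects the aldehyde for the basic step and stores C6 at the level needed for enol ether formation; the acidic methanol also cleaves the tertiary TMS ether.

**Step 16**
Reactants: 24 enone acetal
Product: 25 (2S)-α-hydroxy-β,γ-unsaturated ketone [C1(=O)–C2H(OH)–CH=CMe2]
Conditions: KHMDS (2.3 equiv), THF, −78 °C; (camphorylsulfonyl)oxaziridine (1.5 equiv, enantiomer giving (2S)-25), −78 °C; AcOH quench at −78 °C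
Reagents that add atoms: (camphorylsulfonyl)oxaziridine, CC1(C)C2CCC13CS(=O)(=O)N4OC34C2
Why: C10 is quaternary, so the base can only remove the γ-hydrogen at C4, and the linear dienolate is oxidised at its α-carbon C2 (enolate hydroxylation by an N-sulfonyloxaziridine, with deconjugation); the reagent enantiomer is chosen to furnish the (S)-carbinol needed here.

**Step 17**
Reactants: 25 α-hydroxy ketone acetal
Product: 28 15-O-TBS ether of the target (5R,8S,9S,10S,13S,15R), via cyclic methyl acetal 26 (not isolated), via pyranone enol ether 27 (not isolated)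
Conditions: propionic acid (10 mol%), BHT, mesitylene (0.01 M), 4 Å sieves in a Soxhlet thimble, 110 to 165 °C
Reagents that add atoms: none
Why: Acid-catalysed transacetalisation of the C2 hydroxyl with the C6 acetal gives 26, loss of the second methanol gives the 2-alkenyl-2H-pyran-3(4H)-one 27, and its allyl vinyl ether unit C5=C6–O–C2–C3=C4 undergoes a [3,3] shift that makes C4–C5 and breaks O–C2. The closest known reaction types are the Claisen rearrangement of allyl vinyl ethers made in situ from acetals and the thermal ring contraction of 2-alkenyl-3,4-dihydro-2H-pyrans to cyclohex-3-enecarbaldehydes. The temporary pyran closes by 6-exo attack of the C2 oxygen on the C6 oxocarbenium ion, and the A ring (C1–C5, C10) closes pericyclically through a boat-like bicyclo[2.2.2] array with C2 and C5 as bridgeheads. C5 is the only new stereocentre and is set by suprafacial transfer from C2: the isobutenyl group, cis to C9 on the pyranone, bonds to the C5 face cis to C9, which leaves the formyl group cis to C20. The same event makes C4 the gem-dimethyl quaternary carbon and places the C2=C3 alkene in conjugation with the C1 ketone. The step needs C2 to keep its configuration until the shift (weak acid, high dilution, methanol removed) and needs [3,3] to outrun ionisation or a [1,3] shift, which the radical-stabilising C1 carbonyl on C2 and the conjugated product should secure.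

**Step 18**
Reactants: 28 silyl ether
Product: 29 CNP0521079.1 (target)
Conditions: HF·pyridine, pyridine, THF, 0 °C to rt
Reagents that add atoms: none
Why: Fluoride cleavage of the silyl ether under buffered acidic conditions avoids base, which could epimerise C5 next to the aldehyde.

**Compound list**
1 | benzyl 4-oxobutanoate | O=CCCC(=O)OCc1ccccc1 | starting material
2 | methyl (E)-4-oxopent-2-enoate | COC(=O)/C=C/C(C)=O | starting material
3 | 5-benzyl 1-methyl (3S)-3-formyl-2-(2-oxopropyl)pentanedioate (C2 epimers) | O=C[C@@H](CC(=O)OCc1ccccc1)C(CC(C)=O)C(=O)OC | intermediate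
4 | methyl (2R)-2-[2-(benzyloxy)-2-oxoethyl]-5-oxocyclohex-3-ene-1-carboxylate (C1 epimers) | O=C1C=C[C@@H](CC(=O)OCc2ccccc2)C(C(=O)OC)C1 | intermediate
5 | 2-[(1S)-2-(methoxycarbonyl)-4-oxocyclohexyl]acetic acid (C2 epimers) | O=C1CC[C@@H](CC(=O)O)C(C(=O)OC)C1 | intermediate
6 | 2-[(8S)-7-(methoxycarbonyl)-1,4-dioxaspiro[4.5]decan-8-yl]acetic acid | COC(=O)C1CC2(OCCO2)CC[C@H]1CC(=O)O | intermediate
7 | C8-quaternary aldol adduct (C15 epimers) | C[Si](C)(C)C#CC(O)[C@]1(C(=O)OC)CC2(OCCO2)CC[C@H]1CC(=O)O | intermediate
8 | ynone acid | C[Si](C)(C)C#CC(=O)[C@]1(C(=O)OC)CC2(OCCO2)CC[C@H]1CC(=O)O | intermediate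
9 | ynone allyl ester | C[Si](C)(C)C#CC(=O)[C@]1(C(=O)OC)CC2(OCCO2)CC[C@H]1CC(=O)OCC=C | intermediate
10 | (15S)-propargylic alcohol | C[Si](C)(C)C#C[C@@H](O)[C@]1(C(=O)OC)CC2(OCCO2)CC[C@H]1CC(=O)OCC=C | intermediate
11 | 15-O-TBS ether of 10 | C[Si](C)(C)C#C[C@@H](O[Si](C)(C)C(C)(C)C)[C@]1(C(=O)OC)CC2(OCCO2)CC[C@H]1CC(=O)OCC=C | intermediate
12 | terminal alkyne ketal | C#C[C@@H](O[Si](C)(C)C(C)(C)C)[C@]1(C(=O)OC)CC2(OCCO2)CC[C@H]1CC(=O)OCC=C | intermediate
13 | keto alkyne | C#C[C@@H](O[Si](C)(C)C(C)(C)C)[C@]1(C(=O)OC)CC(=O)CC[C@H]1CC(=O)OCC=C | intermediate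
14 | (8S,9S,13S,15R)-bicyclo[3.2.1]octane diester | C=C1[C@@H](O[Si](C)(C)C(C)(C)C)[C@]2(C(=O)OC)C[C@@]1(O)CC[C@H]2CC(=O)OCC=C | intermediate
15 | hydroxymethyl ester (C10 epimers) | C=C1[C@@H](O[Si](C)(C)C(C)(C)C)[C@]2(C(=O)OC)C[C@@]1(O)CC[C@H]2C(CO)C(=O)OCC=C | intermediate
16 | 7,20-δ-lactone allyl ester (C10 epimers) | C=C1[C@@H](O[Si](C)(C)C(C)(C)C)[C@]23C[C@@]1(O)CC[C@H]2C(COC3=O)C(=O)OCC=C | intermediate
17 | silyl ketene acetal (13-OTMS) | C=C1[C@@H](O[Si](C)(C)C(C)(C)C)[C@]23C[C@@]1(O[Si](C)(C)C)CC[C@H]2C(COC3=O)=C(O[Si](C)(C)C)OCC=C | intermediate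
18 | trimethylsilyl ester of 19 | C=C1[C@@H](O[Si](C)(C)C(C)(C)C)[C@]23C[C@@]1(O[Si](C)(C)C)CC[C@H]2[C@](CC=C)(COC3=O)C(=O)O[Si](C)(C)C | intermediate
19 | (10R)-C10-allyl lactone acid (13-OTMS; 15-OTBS) | C=C1[C@@H](O[Si](C)(C)C(C)(C)C)[C@]23C[C@@]1(O[Si](C)(C)C)CC[C@H]2[C@](CC=C)(COC3=O)C(=O)O | intermediate
20 | acid chloride of 19 | C=C1[C@@H](O[Si](C)(C)C(C)(C)C)[C@]23C[C@@]1(O[Si](C)(C)C)CC[C@H]2[C@](CC=C)(COC3=O)C(=O)Cl | intermediate
21 | (E)-enone | C=C1[C@@H](O[Si](C)(C)C(C)(C)C)[C@]23C[C@@]1(O[Si](C)(C)C)CC[C@H]2[C@](CC=C)(COC3=O)C(=O)/C=C/C(C)C | intermediate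
22 | diol from the allyl group | C=C1[C@@H](O[Si](C)(C)C(C)(C)C)[C@]23C[C@@]1(O[Si](C)(C)C)CC[C@H]2[C@](CC(O)CO)(COC3=O)C(=O)/C=C/C(C)C | intermediate
23 | C6 aldehyde | C=C1[C@@H](O[Si](C)(C)C(C)(C)C)[C@]23C[C@@]1(O[Si](C)(C)C)CC[C@H]2[C@](CC=O)(COC3=O)C(=O)/C=C/C(C)C | intermediate
24 | C6 dimethyl acetal (13-OH free) | C=C1[C@@H](O[Si](C)(C)C(C)(C)C)[C@]23C[C@@]1(O)CC[C@H]2[C@](CC(OC)OC)(COC3=O)C(=O)/C=C/C(C)C | intermediate
25 | (2S)-α-hydroxy ketone | C=C1[C@@H](O[Si](C)(C)C(C)(C)C)[C@]23C[C@@]1(O)CC[C@H]2[C@](CC(OC)OC)(COC3=O)C(=O)[C@@H](O)C=C(C)C | intermediate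
26 | cyclic methyl acetal (6-methoxytetrahydropyran-3-one spiro at C10; C6 anomers) | C=C1[C@@H](O[Si](C)(C)C(C)(C)C)[C@]23C[C@@]1(O)CC[C@H]2[C@@]4(COC3=O)CC(OC)O[C@@H](C=C(C)C)C4=O | intermediate
27 | 2-(2-methylprop-1-enyl)-2H-pyran-3(4H)-one spiro at C10 | C=C1[C@@H](O[Si](C)(C)C(C)(C)C)[C@]23C[C@@]1(O)CC[C@H]2[C@@]4(COC3=O)C=CO[C@@H](C=C(C)C)C4=O | intermediate
28 | 15-O-TBS ether of the target | C=C1[C@@H](O[Si](C)(C)C(C)(C)C)[C@]23C[C@@]1(O)CC[C@H]2[C@]1(COC3=O)C(=O)C=CC(C)(C)[C@H]1C=O | intermediate
29 | CNP0521079.1 (5R,8S,9S,10S,13S,15R) | C=C1[C@@H](O)[C@]23C[C@@]1(O)CC[C@H]2[C@]1(COC3=O)C(=O)C=CC(C)(C)[C@H]1C=O | target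

**Count**
Total steps: 18. Longest linear sequence: 18 steps (from 1 or 2).

**Steps most likely to fail**

Step 17. Acid-promoted enolisation at C2 may erase the configuration that is to be transferred, and the shift through the congested boat (C4 and C10 both become or are quaternary) may be slow enough for decomposition to compete. The fallback sets out from 25 and avoids both the thermal step and the dependence on C2. Methyl chloroformate and pyridine should give the C2 methyl carbonate F1, and wet acetone with an acidic resin should free the keto aldehyde carbonate F2. Pd(PPh3)4 with catalytic pyrrolidine in DMSO at rt should then close the A ring by Tsuji–Trost α-allylation of the aldehyde through its enamine, which attacks the γ-terminus C4 of the π-allyl in a six-membered closure. This returns to 28; C5 would then be set under substrate control in the ring closure.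

Step 12. The C10 enolate carries a β-acyloxy group, so β-elimination of the C7 carboxylate (opening of the lactone) may outrun O-silylation.

Step 16. Oxygen transfer to the acyclic dienolate may show poor facial selectivity if reagent and substrate control are mismatched. The fallback sets out from 24 and moves the stereo-determining event to a ketone reduction. Hydroxylation with achiral 2-(phenylsulfonyl)-3-phenyloxaziridine gives 25 together with its C2 epimer F3. Dess–Martin oxidation of the mixture gives the 1,2-diketone F4. Transfer hydrogenation with RuCl(TsDPEN)(p-cymene), in the enantiomer that leads to the (2S)-carbinol, and HCO2H/Et3N should reduce the less hindered, alkenyl-flanked C2 carbonyl under catalyst control and return to 25.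

Further compounds
F1 | step 17 | C2 methyl carbonate of 25 | C=C1[C@@H](O[Si](C)(C)C(C)(C)C)[C@]23C[C@@]1(O)CC[C@H]2[C@](CC(OC)OC)(COC3=O)C(=O)[C@@H](OC(=O)OC)C=C(C)C
F2 | step 17 | keto aldehyde carbonate | C=C1[C@@H](O[Si](C)(C)C(C)(C)C)[C@]23C[C@@]1(O)CC[C@H]2[C@](CC=O)(COC3=O)C(=O)[C@@H](OC(=O)OC)C=C(C)C
F3 | step 16 | (2R) epimer of 25 | C=C1[C@@H](O[Si](C)(C)C(C)(C)C)[C@]23C[C@@]1(O)CC[C@H]2[C@](CC(OC)OC)(COC3=O)C(=O)[C@H](O)C=C(C)C
F4 | step 16 | 1,2-diketone | C=C1[C@@H](O[Si](C)(C)C(C)(C)C)[C@]23C[C@@]1(O)CC[C@H]2[C@](CC(OC)OC)(COC3=O)C(=O)C(=O)C=C(C)C
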